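The two labelled bonds define a formal [3+3] annulation that builds ring C. The route below is a proposal, and every step is a known reaction type.

Ring A is the lactone, ring B the cycloheptane C4a–C5–C6–C7–C19–C11–C11a, ring C the cyclohexane C7–C8–C9–C10–C11–C19 (xenicane numbering). Ring C is cut at C9–C10 and at the quaternary C7–C19 bond into two three-carbon pieces. The anti relation of the C8–O and C7–C19 bonds at the methyl-bearing C7 is the imprint of anti opening of an epoxide, and C19–C11–C10 is a trimethylenemethane unit. In one flask the triflate of (2S,3S)-2,3-epoxygeraniol, an acyclic terpene, is coupled with a 2-(silylmethyl)allyl Grignard reagent (C9–C10) and then cyclised by epoxide–allylsilane closure (C7–C19). Ring B and the lactone follow by chromium-mediated closure and alkenylcopper addition.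

Key step: step 3

Remark: numbering is C1 lactone carbonyl, O2, C3 (OCH2), C4 (ring alkylidene carbon), C4a, C5, C6, C7 (quaternary, methyl C18), C8 (CHOH), C9, C10, C11 (tertiary carbinol), C11a, C12–C15 side chain with methyls C16 and C17, C19 (one-carbon bridge); compounds 1, 4 and 13 are assumed to be commercial.

Step 1
Reactants: 1 geraniol, (2E)-3,7-dimethylocta-2,6-dien-1-ol
Product: 2 [(2S,3S)-3-methyl-3-(4-methylpent-3-en-1-yl)oxiran-2-yl]methanol
Conditions: Ti(OiPr)4 (5 mol%), L-(+)-diethyl tartrate (6 mol%), t-BuOOH, 4 Å molecular sieves, CH2Cl2, −20 °C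
Reagents that add atoms: tert-butyl hydroperoxide, CC(C)(C)OO
Why: Sharpless asymmetric epoxidation touches only the allylic alcohol alkene, and L-(+)-tartrate should deliver oxygen to the face that gives the (2S,3S)-epoxide, which fixes C8 and, after inversion in step 3, C7.

Step 2
Reactants: 2 [(2S,3S)-3-methyl-3-(4-methylpent-3-en-1-yl)oxiran-2-yl]methanol
Product: 3 [(2S,3S)-3-methyl-3-(4-methylpent-3-en-1-yl)oxiran-2-yl]methyl trifluoromethanesulfonate
Conditions: Tf2O, 2,6-lutidine, CH2Cl2, −78 °C; cold aqueous work-up, used at once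
Reagents that add atoms: trifluoromethanesulfonic anhydride, O=S(=O)(OS(=O)(=O)C(F)(F)F)C(F)(F)F
Why: O-sulfonylation of the primary alcohol at low temperature leaves both stereocentres untouched and turns C9 into the first electrophilic site of the three-carbon bis-electrophile.

Step 3
Reactants: 3 [(2S,3S)-3-methyl-3-(4-methylpent-3-en-1-yl)oxiran-2-yl]methyl trifluoromethanesulfonate; 4 [2-(chloromethyl)prop-2-en-1-yl](trimethyl)silane
Product: 7 (1S,2S)-2-methyl-4-methylidene-2-(4-methylpent-3-en-1-yl)cyclohexan-1-ol, via silylmethylallyl Grignard reagent 5 (not isolated), via epoxy allylsilane 6 (not isolated)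
Conditions: 4, Mg, Et2O, 0 °C (gives 5); add to 3, CuBr·SMe2 (5 mol%), Et2O, −78 → −30 °C; then CH2Cl2, BF3·OEt2, −78 → −40 °C; NaHCO3 (aq), then K2CO3, MeOH
Reagents that add atoms: none
Why: Grignard reagent 5, whose two CH2 termini are equivalent, displaces the primary triflate of 3 under copper catalysis (SN2 at the CH2 carbon, C9–C10) faster than it opens the hindered trisubstituted epoxide, giving 6 with the allylsilane terminus placed for ring closure. BF3 then activates the epoxide and the CH2= terminus attacks the tertiary carbon C7 anti to the departing oxygen through a chair transition state; this 6-endo opening at the more substituted carbon closes ring C (C7–C19), and the β-silyl cation at C11 loses silicon to leave the exocyclic methylene. Both events are known reaction types, the copper-catalysed Grignard coupling of epoxy sulfonates and the allylsilane-terminated epoxide cyclisation (a cation–olefin cyclisation), run here in one flask as a formal [3+3] annulation of a bis-electrophile with a trimethylenemethane dianion equivalent. C8 keeps the configuration set in step 1 and the quaternary C7 is formed with inversion, so the (2S,3S)-epoxide maps onto 7S,8S with the C8–O and C7–C19 bonds anti. The step needs substitution before any epoxide opening (triflate leaving group, low temperature, ether without THF) and cyclisation by the allylsilane in preference to the remote trisubstituted alkene or a hydride-shift rearrangement of the epoxide; the higher nucleophilicity of the allylsilane and the six-membered chair should secure this.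

Step 4
Reactants: 7 (1S,2S)-2-methyl-4-methylidene-2-(4-methylpent-3-en-1-yl)cyclohexan-1-ol
Product: 8 triethyl{[(1S,2S)-2-methyl-4-methylidene-2-(4-methylpent-3-en-1-yl)cyclohexyl]oxy}silane
Conditions: Et3SiOTf, 2,6-lutidine, CH2Cl2, −78 → 0 °C
Reagents that add atoms: triethylsilyl trifluoromethanesulfonate, CC[Si](CC)(CC)OS(=O)(=O)C(F)(F)F
Why: Silyl ether formation on the hindered secondary alcohol blocks lactol formation and oxa-Michael addition of the C8 oxygen in steps 5 to 7.

Step 5
Reactants: 8 triethyl{[(1S,2S)-2-methyl-4-methylidene-2-(4-methylpent-3-en-1-yl)cyclohexyl]oxy}silane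
Product: 9 3-[(1S,2S)-1-methyl-5-oxo-2-(triethylsilyloxy)cyclohexyl]propanal
Conditions: O3, CH2Cl2/MeOH, −78 °C; then Me2S, −78 → 25 °C; used crude
Reagents that add atoms: ozone, [O-][O+]=O
Why: Ozonolysis with reductive work-up cleaves both alkenes at once, so the exocyclic methylene becomes the C11 ketone and the trisubstituted alkene becomes the C4a aldehyde.

Step 6
Reactants: 9 3-[(1S,2S)-1-methyl-5-oxo-2-(triethylsilyloxy)cyclohexyl]propanal
Product: 10 methyl (2Z)-2-iodo-5-[(1S,2S)-1-methyl-5-oxo-2-(triethylsilyloxy)cyclohexyl]pent-2-enoate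
Conditions: Ph3P=CHCO2Me, N-iodosuccinimide, CH2Cl2, −20 °C; K2CO3; then 9, 25 °C
Reagents that add atoms: methyl (triphenylphosphoranylidene)acetate, COC(=O)C=P(c1ccccc1)(c1ccccc1)c1ccccc1; N-iodosuccinimide, O=C1CCC(=O)N1I
Why: Wittig olefination with the α-iodo ylide made in situ should react with the aldehyde and not the ketone and, as a stabilised ylide, place the ester trans to the chain, giving the (Z)-α-iodo enoate that carries C1 and C11a.

Step 7
Reactants: 10 methyl (2Z)-2-iodo-5-[(1S,2S)-1-methyl-5-oxo-2-(triethylsilyloxy)cyclohexyl]pent-2-enoate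
Product: 11 methyl (1R,6S,7S)-1-hydroxy-6-methyl-7-(triethylsilyloxy)bicyclo[4.3.1]dec-2-ene-2-carboxylate
Conditions: CrCl2 (6 equiv), NiCl2 (2 mol%), DMF, 25 °C, high dilution
Reagents that add atoms: none
Why: In this Nozaki–Hiyama–Kishi reaction zerovalent nickel inserts into the C–I bond and transmetalation gives an alkenyl derivative of trivalent chromium that adds to the C11 ketone and closes ring B; because C11a is tied to C7 through C4a–C5–C6 it can only bond cis to C6 on ring C, which fixes C11 as R.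

Step 8
Reactants: 11 methyl (1R,6S,7S)-1-hydroxy-6-methyl-7-(triethylsilyloxy)bicyclo[4.3.1]dec-2-ene-2-carboxylate
Product: 12 methyl (1R,6S,7S)-6-methyl-1,7-bis(triethylsilyloxy)bicyclo[4.3.1]dec-2-ene-2-carboxylate
Conditions: Et3SiOTf, 2,6-lutidine, CH2Cl2, 0 °C
Reagents that add atoms: triethylsilyl trifluoromethanesulfonate, CC[Si](CC)(CC)OS(=O)(=O)C(F)(F)F
Why: Silylation of the tertiary bridgehead alcohol protects the β-hydroxy ester against retro-aldol cleavage during the base equilibration in step 12.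

Step 9
Reactants: 13 4-{[tert-butyl(dimethyl)silyl]oxy}but-2-yn-1-ol
Product: 14 (2Z)-4-{[tert-butyl(dimethyl)silyl]oxy}-3-iodobut-2-en-1-ol
Conditions: NaAlH2(OCH2CH2OCH3)2, THF, 0 °C; EtOAc; then I2, −78 → 0 °C
Reagents that add atoms: iodine, II
Why: trans-Hydroalumination directed by the free propargylic alkoxide puts hydride on the carbon next to CH2OH and aluminium on the distal carbon, and iodinolysis with retention should give the (Z)-iodoalkene with iodine next to CH2OSi.

Step 10
Reactants: 14 (2Z)-4-{[tert-butyl(dimethyl)silyl]oxy}-3-iodobut-2-en-1-ol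
Product: 16 (3E,5Z)-7-{[tert-butyl(dimethyl)silyl]oxy}-6-iodohepta-3,5-dien-2-one, via iodo enal 15 (not isolated)
Conditions: MnO2, Ph3P=CHC(O)CH3, CH2Cl2, 25 °C
Reagents that add atoms: 1-(triphenylphosphoranylidene)propan-2-one, CC(=O)C=P(c1ccccc1)(c1ccccc1)c1ccccc1
Why: Tandem allylic oxidation and Wittig olefination traps the isomerisation-prone (Z)-β-iodo enal as it forms, and the stabilised ylide should give the (E)-enone.

Step 11
Reactants: 16 (3E,5Z)-7-{[tert-butyl(dimethyl)silyl]oxy}-6-iodohepta-3,5-dien-2-one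
Product: 18 tert-butyl{[(2Z,4E)-2-iodo-6-methyl-6-(triethylsilyloxy)hepta-2,4-dien-1-yl]oxy}dimethylsilane, via lithium alkoxide 17 (not isolated)
Conditions: MeLi, CeCl3, THF, −78 °C; then Et3SiOTf, −78 → 0 °C
Reagents that add atoms: methyllithium, [Li]C; triethylsilyl trifluoromethanesulfonate, CC[Si](CC)(CC)OS(=O)(=O)C(F)(F)F
Why: 1,2-Addition of the organocerium reagent to the dienone (no conjugate addition and no iodine–lithium exchange at −78 °C) is followed by O-silylation of the tertiary alkoxide in the same flask.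

Step 12
Reactants: 12 methyl (1R,6S,7S)-6-methyl-1,7-bis(triethylsilyloxy)bicyclo[4.3.1]dec-2-ene-2-carboxylate; 18 tert-butyl{[(2Z,4E)-2-iodo-6-methyl-6-(triethylsilyloxy)hepta-2,4-dien-1-yl]oxy}dimethylsilane
Product: 21 methyl (1R,2R,3S,6S,7S)-3-[(2E,4E)-1-{[tert-butyl(dimethyl)silyl]oxy}-6-methyl-6-(triethylsilyloxy)hepta-2,4-dien-2-yl]-6-methyl-1,7-bis(triethylsilyloxy)bicyclo[4.3.1]decane-2-carboxylate, via alkenyllithium 19 (not isolated), via C11a-epimeric ester 20 (not isolated)
Conditions: 18, t-BuLi (2 equiv), Et2O, −78 °C (gives 19); CuI, then BF3·OEt2, −78 °C; 12, −78 → −40 °C; NH4Cl (aq); then NaOMe (cat.), MeOH, 25 °C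
Reagents that add atoms: none
Why: Organocopper 1,4-addition with retention of the alkenyl geometry (which becomes the 4(12)E alkylidene) should occur on the face of the ring B enoate remote from the C8–C9–C10 bridge and so set C4a, and methoxide equilibration of the ester-bearing C11a should give the trans 4a,11a arrangement.

Step 13
Reactants: 21 methyl (1R,2R,3S,6S,7S)-3-[(2E,4E)-1-{[tert-butyl(dimethyl)silyl]oxy}-6-methyl-6-(triethylsilyloxy)hepta-2,4-dien-2-yl]-6-methyl-1,7-bis(triethylsilyloxy)bicyclo[4.3.1]decane-2-carboxylate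
Product: 23 CNP0116574.1 (target), via tetraol methyl ester 22 (not isolated)
Conditions: HF·pyridine, pyridine, THF, 0 → 25 °C; then 2-hydroxypyridine (cat.), toluene, 50 °C
Reagents that add atoms: none
Why: Buffered fluoride cleaves the four silyl ethers without forming free alkoxides (sparing the tertiary dienyl alcohol and the β-hydroxy ester), and the freed C3 hydroxyl should close the δ-lactone on the C1 methyl ester by transesterification with no stereocentre affected.

Compound list
1 | geraniol, (2E)-3,7-dimethylocta-2,6-dien-1-ol | CC(C)=CCC/C(C)=C/CO | starting material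
2 | [(2S,3S)-3-methyl-3-(4-methylpent-3-en-1-yl)oxiran-2-yl]methanol | OC[C@@H]1O[C@@]1(C)CCC=C(C)C | intermediate
3 | [(2S,3S)-3-methyl-3-(4-methylpent-3-en-1-yl)oxiran-2-yl]methyl trifluoromethanesulfonate | O=S(=O)(OC[C@@H]1O[C@@]1(C)CCC=C(C)C)C(F)(F)F | intermediate
4 | [2-(chloromethyl)prop-2-en-1-yl](trimethyl)silane | C[Si](C)(C)CC(=C)CCl | starting material
5 | chloro{2-[(trimethylsilyl)methyl]prop-2-en-1-yl}magnesium | C[Si](C)(C)CC(=C)C[Mg]Cl | intermediate
6 | trimethyl{2-methylidene-4-[(2S,3S)-3-methyl-3-(4-methylpent-3-en-1-yl)oxiran-2-yl]butyl}silane | C[Si](C)(C)CC(=C)CC[C@@H]1O[C@@]1(C)CCC=C(C)C | intermediate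
7 | (1S,2S)-2-methyl-4-methylidene-2-(4-methylpent-3-en-1-yl)cyclohexan-1-ol | CC(C)=CCC[C@@]1(C)CC(=C)CC[C@@H]1O | intermediate
8 | triethyl{[(1S,2S)-2-methyl-4-methylidene-2-(4-methylpent-3-en-1-yl)cyclohexyl]oxy}silane | CC(C)=CCC[C@@]1(C)CC(=C)CC[C@@H]1O[Si](CC)(CC)CC | intermediate
9 | 3-[(1S,2S)-1-methyl-5-oxo-2-(triethylsilyloxy)cyclohexyl]propanal | O=CCC[C@@]1(C)CC(=O)CC[C@@H]1O[Si](CC)(CC)CC | intermediate
10 | methyl (2Z)-2-iodo-5-[(1S,2S)-1-methyl-5-oxo-2-(triethylsilyloxy)cyclohexyl]pent-2-enoate | COC(=O)/C(I)=C/CC[C@@]1(C)CC(=O)CC[C@@H]1O[Si](CC)(CC)CC | intermediate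
11 | methyl (1R,6S,7S)-1-hydroxy-6-methyl-7-(triethylsilyloxy)bicyclo[4.3.1]dec-2-ene-2-carboxylate | COC(=O)C2=CCC[C@@]1(C)C[C@]2(O)CC[C@@H]1O[Si](CC)(CC)CC | intermediate
12 | methyl (1R,6S,7S)-6-methyl-1,7-bis(triethylsilyloxy)bicyclo[4.3.1]dec-2-ene-2-carboxylate | COC(=O)C2=CCC[C@@]1(C)C[C@]2(O[Si](CC)(CC)CC)CC[C@@H]1O[Si](CC)(CC)CC | intermediate
13 | 4-{[tert-butyl(dimethyl)silyl]oxy}but-2-yn-1-ol | OCC#CCO[Si](C)(C)C(C)(C)C | starting material
14 | (2Z)-4-{[tert-butyl(dimethyl)silyl]oxy}-3-iodobut-2-en-1-ol | OC/C=C(\I)/CO[Si](C)(C)C(C)(C)C | intermediate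
15 | (2Z)-4-{[tert-butyl(dimethyl)silyl]oxy}-3-iodobut-2-enal | O=C/C=C(\I)/CO[Si](C)(C)C(C)(C)C | intermediate
16 | (3E,5Z)-7-{[tert-butyl(dimethyl)silyl]oxy}-6-iodohepta-3,5-dien-2-one | CC(=O)/C=C/C=C(\I)/CO[Si](C)(C)C(C)(C)C | intermediate
17 | lithium (3E,5Z)-7-{[tert-butyl(dimethyl)silyl]oxy}-6-iodo-2-methylhepta-3,5-dien-2-olate | [Li+].CC(C)([O-])/C=C/C=C(\I)/CO[Si](C)(C)C(C)(C)C | intermediate
18 | tert-butyl{[(2Z,4E)-2-iodo-6-methyl-6-(triethylsilyloxy)hepta-2,4-dien-1-yl]oxy}dimethylsilane | CC(C)(O[Si](CC)(CC)CC)/C=C/C=C(\I)/CO[Si](C)(C)C(C)(C)C | intermediate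
19 | alkenyllithium from 18 (lithium in place of iodine, geometry retained) | CC(C)(O[Si](CC)(CC)CC)/C=C/C=C(\[Li])/CO[Si](C)(C)C(C)(C)C | intermediate
20 | methyl (1R,2S,3S,6S,7S)-3-[(2E,4E)-1-{[tert-butyl(dimethyl)silyl]oxy}-6-methyl-6-(triethylsilyloxy)hepta-2,4-dien-2-yl]-6-methyl-1,7-bis(triethylsilyloxy)bicyclo[4.3.1]decane-2-carboxylate (C11a epimer of 21) | CC(C)(O[Si](CC)(CC)CC)/C=C/C=C(/CO[Si](C)(C)C(C)(C)C)[C@H]1CC[C@@]2(C)C[C@](O[Si](CC)(CC)CC)(CC[C@@H]2O[Si](CC)(CC)CC)[C@H]1C(=O)OC | intermediate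
21 | methyl (1R,2R,3S,6S,7S)-3-[(2E,4E)-1-{[tert-butyl(dimethyl)silyl]oxy}-6-methyl-6-(triethylsilyloxy)hepta-2,4-dien-2-yl]-6-methyl-1,7-bis(triethylsilyloxy)bicyclo[4.3.1]decane-2-carboxylate | CC(C)(O[Si](CC)(CC)CC)/C=C/C=C(/CO[Si](C)(C)C(C)(C)C)[C@H]1CC[C@@]2(C)C[C@](O[Si](CC)(CC)CC)(CC[C@@H]2O[Si](CC)(CC)CC)[C@@H]1C(=O)OC | intermediate
22 | methyl (1R,2R,3S,6S,7S)-3-[(2E,4E)-1,6-dihydroxy-6-methylhepta-2,4-dien-2-yl]-1,7-dihydroxy-6-methylbicyclo[4.3.1]decane-2-carboxylate | CC(C)(O)/C=C/C=C(/CO)[C@H]1CC[C@@]2(C)C[C@](O)(CC[C@@H]2O)[C@@H]1C(=O)OC | intermediate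
23 | CNP0116574.1: (4aS,7S,8S,11R,11aR)-lactone with C8 and C11 hydroxyls, C7 methyl, C19 bridge and the (4(12)E,13E)-dienyl tertiary alcohol side chain | CC(C)(O)/C=C/C=C1/COC(=O)[C@@H]2[C@@H]1CC[C@@]1(C)C[C@]2(O)CC[C@@H]1O | target

Total step count: 13. Longest linear sequence: 10 steps (steps 1 to 8, 12 and 13); steps 9 to 11 make the side-chain fragment.

Steps most likely to fail

Step 3. The Grignard reagent may open the epoxide before it displaces the triflate, or the Lewis acid added to the unpurified mixture may trigger hydride-shift rearrangement of the epoxide instead of ring closure. The fallback sets out from 3 and comes back at 9. The dianion of methyl acetoacetate (NaH, n-BuLi, THF) is alkylated at its terminal carbon by 3 to form C9–C10 and give the epoxy β-keto ester F1. SnCl4 in CH2Cl2 at −78 °C then closes ring C by attack of the enol carbon on the tertiary epoxide carbon (C7–C19), giving the cyclic β-keto ester F2. Krapcho decarboxylation (LiCl, wet DMSO, heat) gives the hydroxy ketone F3, Et3SiOTf gives the silyl ether F4, and ozonolysis of the one remaining alkene gives 9.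

Step 12. Addition to the hindered trisubstituted enoate may be too slow, or the reagent may approach from the wrong face. The fallback sets out from 11 and comes back at 21. The free tertiary alcohol of 11 is converted to its chloromagnesium alkoxide (t-BuMgCl), which binds the alkenylmagnesium bromide made from 19 and MgBr2 and delivers the alkenyl group within the complex to C4a on the face of the C11 oxygen (alkoxide-directed conjugate addition), giving the hydroxy ester F8. Silylation with Et3SiOTf and the methoxide equilibration of step 12 then lead to 21.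

Step 7. Protonolysis of the alkenylchromium species (loss of iodine without C–C bond formation) may outrun the slow seven-membered closure onto a ketone. The fallback sets out from 9 and comes back at 11. Wittig olefination of 9 with Ph3P=CHCO2Me gives the (E)-enoate F5. Me2AlSPh adds 1,4 and the aluminium enolate closes ring B by intramolecular aldol addition to the C11 ketone, giving the β-phenylthio ester F6. Oxidation with mCPBA at −78 °C gives the sulfoxide F7, and thermal syn-elimination in toluene gives 11.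

Further compounds
F1 | step 3 | methyl 5-[(2S,3S)-3-methyl-3-(4-methylpent-3-en-1-yl)oxiran-2-yl]-3-oxopentanoate | COC(=O)CC(=O)CC[C@@H]1O[C@@]1(C)CCC=C(C)C
F2 | step 3 | methyl (5S,6S)-5-hydroxy-6-methyl-6-(4-methylpent-3-en-1-yl)-2-oxocyclohexane-1-carboxylate | COC(=O)C1C(=O)CC[C@H](O)[C@@]1(C)CCC=C(C)C
F3 | step 3 | (3S,4S)-4-hydroxy-3-methyl-3-(4-methylpent-3-en-1-yl)cyclohexan-1-one | O=C1CC[C@H](O)[C@@](C)(CCC=C(C)C)C1
F4 | step 3 | (3S,4S)-3-methyl-3-(4-methylpent-3-en-1-yl)-4-(triethylsilyloxy)cyclohexan-1-one | O=C1CC[C@H](O[Si](CC)(CC)CC)[C@@](C)(CCC=C(C)C)C1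
F5 | step 7 | methyl (2E)-5-[(1S,2S)-1-methyl-5-oxo-2-(triethylsilyloxy)cyclohexyl]pent-2-enoate | COC(=O)/C=C/CC[C@@]1(C)CC(=O)CC[C@@H]1O[Si](CC)(CC)CC
F6 | step 7 | methyl (1R,6S,7S)-1-hydroxy-6-methyl-3-(phenylsulfanyl)-7-(triethylsilyloxy)bicyclo[4.3.1]decane-2-carboxylate | COC(=O)C2C(Sc3ccccc3)CC[C@@]1(C)C[C@]2(O)CC[C@@H]1O[Si](CC)(CC)CC
F7 | step 7 | methyl (1R,6S,7S)-3-(benzenesulfinyl)-1-hydroxy-6-methyl-7-(triethylsilyloxy)bicyclo[4.3.1]decane-2-carboxylate | COC(=O)C2C(S(=O)c3ccccc3)CC[C@@]1(C)C[C@]2(O)CC[C@@H]1O[Si](CC)(CC)CC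
F8 | step 12 | methyl (1R,3S,6S,7S)-3-[(2E,4E)-1-{[tert-butyl(dimethyl)silyl]oxy}-6-methyl-6-(triethylsilyloxy)hepta-2,4-dien-2-yl]-1-hydroxy-6-methyl-7-(triethylsilyloxy)bicyclo[4.3.1]decane-2-carboxylate | CC(C)(O[Si](CC)(CC)CC)/C=C/C=C(/CO[Si](C)(C)C(C)(C)C)[C@H]1CC[C@@]2(C)C[C@](O)(CC[C@@H]2O[Si](CC)(CC)CC)C1C(=O)OC
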